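The data are simulated for an exercise, noise included.

If Q enters the main step once, the amber run, charged with 0.750 M of Q against 0.500 M in the grey run, makes Z 1.50 times as fast as the grey run; that first order is the zero of the scale.

| flask | L | Q | time |
|---|---|---|---|
| grey | 0.200 M | 0.500 M |  |
| amber | 0.200 M | 0.750 M |  |
| red | 0.0660 M | 0.250 M | 33 min |

- grey run (time / min: [Z] / M): 1.3: 0.0236; 2.3: 0.0341; 3.9: 0.0465; 6.6: 0.0603; 11: 0.0795; 19: 0.0844; 33: 0.0905
- amber run (time / min: [Z] / M): 1.3: 0.0357; 2.3: 0.0535; 3.9: 0.0771; 6.6: 0.0906; 11: 0.1044; 19: 0.1137; 33: 0.1185

(each reading ± 0.002 M)

1. apparent order in [Q] of the starting rate, round the charge of the grey run (the rate where two percent of its L have turned into Z)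
2. Z in the red run at 33 min, as a share of the L charged
3. which of these the readings show (the product speeds the reaction / the product binds the second partner / two substrates go astray together / the product decays / nothing beyond the main steps)

- Overall: L + Q -> Z.
- Constant volume, constant temperature.
- What is held in complexes is read along with the free species.
- "The second partner" is Q.
- An order is taken over about fifteen percent of the charge, up and down.

The grey run descends a ladder of rates. Up to 3.9 min, Z forms at 0.0119 M/min on average, and from 19 min to 33 min at 4.36 × 10⁻⁴ M/min, which is 27.4 times slower. By the overall equation, Q still stands at 0.409 M there, and Z has reached 0.0905 M from 0.200 M of L. L has therefore left by another road, which I take to be two L pairing. With Q in excess, I treat the main step as pseudo-first-order and let its rate constant scale as a power of Q. At 3.9 min the scatter of 0.002 M is small beside Z, and the amber run gives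

order = ln(amber Z / grey Z) / ln(Q ratio) = 1.25

This is a reading, and it leans low, since the amber run has by then turned more L into Z. The clock factor is a flask's main-step constant over that of the grey run, the Q ratio raised to this order:

red clock factor = 0.421

So 33 min in the red run corresponds to 13.9 min in the grey run, or 8.38 min in the amber run. Between the readings these give

grey share = 40.6 %
amber share = 48.1 %

The red run's ratio of main step to pairing, the clock factor over its L charge, lies 0.483 of the logarithmic way from grey to amber, so my estimate is 44.2 %.

The forecast gives an order of 1 (0.8 to 1.2), 51 % (45 % to 58 %) and "two substrates go astray together": “Early rates scale about 1.5-fold for 1.5-fold Q, so the order is about 1.” My order is higher and my share lower.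

The flask gives an order of 1.4, 43.6 % and "two substrates go astray together".

    2 Q ⇌ Q2, settled at all times (3.050 /M)
    L + Q2 → Z + Q (0.8100 /M/min)
    2 L → Dz (0.7380 /M/min)

At the start of the red run, Q2 stood in balance with Q at 0.0568 M, which is 0.400 of its starting level in the grey run, beside a clock factor of 0.421. In that red run Q2 carried L to Z while two L paired to Dz, L going at the start to Z at 0.0460 /min and into Dz at 0.0974 /min, and by 33 min Z stood at 43.6 % of the L charged.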